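The target in the ochre flask climbed to a reading of 24.3% of the charge at 8.00 h and then fell. I had to choose what to do with that flask at 40 h: leave it, heat it, take target out, or add free catalyst.

| setting | ochre | blue | flask |
|---|---|---|---|
| starting material | 20 mM | 20 mM | 20 mM |
| second substrate | 40 mM | 40 mM | 40.0 mM |
| free catalyst | 100 µM | 100 µM | 100 µM |
| temperature | 100 °C | 85 °C | 100 °C |
| remark | the very flask that is asked about, followed so far | run made earlier |  |
| time |  |  | 40 h |

| run | time / h | target / % |
|---|---|---|
| ochre | 2.50 | 17.0 |
| ochre | 4.00 | 21.4 |
| ochre | 8.00 | 24.3 |
| ochre | 12.0 | 23.0 |
| ochre | 20.0 | 17.2 |
| ochre | 30.0 | 13.7 |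
| blue | 5.00 | 13.0 |
| blue | 8.00 | 19.0 |
| blue | 15.0 | 25.6 |
| blue | 25.0 | 28.0 |
| blue | 40.0 | 25.3 |
| blue | 60.0 | 22.3 |

(readings scatter by 0.5 percentage points)

- percentages count the starting material that a species holds: one side product counts as two
- removed target is counted in
- reactions considered so far: starting material + free catalyst <-> catalyst intermediate A; catalyst intermediate A -> free catalyst + target; second substrate + free catalyst <-> catalyst intermediate B; catalyst intermediate B -> free catalyst + second product; starting material + target -> side product; free catalyst + target -> spent catalyst A; catalyst intermediate A -> spent catalyst B
- additions bring no volume worth counting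

- theta: at 40 h raise the temperature by 20 K, then wait 40 h
- delta: at 40 h take out 90% of the target then present, then wait 40 h
- beta: change nothing and wait 40 h more
- gamma: at 40 h add free catalyst, 100% of the amount charged, then wait 40 h

1. target, in percent of the starting material first charged, at 40 h
2. the option that brings most further target ("none" if no option brings more than 2 percentage points) (theta / delta / beta / gamma / none)
3. target present, with what was taken out counted in, in percent of the starting material first charged, after beta
4. target present, with what was taken out counted in, in percent of the starting material first charged, after gamma

I made the choice with one quantity, the tail rate: the net fraction of the target lost per hour between the last two ochre readings, 0.0228 /h. It is a pseudo-first-order constant for as long as the starting material changes slowly. Over the two readings before, the same reckoning gave 0.0363 /h, so the tail rate read lower than the earlier one, which fits a loss that uses up starting material too.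

Held constant, the tail rate carried the last ochre reading to 10.9% at 40 h and 4.39% after 40 h more. Because the tail rate read lower than the earlier one, I took the second figure as a low one. Waiting therefore meant losing target. The blue flask, at its lower temperature, gave a tail rate of 0.00631 /h, less than the ochre one, though over later hours, so I expected heat to hasten the loss. Taking target out could protect what stood.

Averaged up to the first ochre reading, target appeared at 0.0680 /h of the charge, far faster than the 0.00312 /h of the charge lost at the last reading. That early figure belonged to the first hours of the flask, with fresh free catalyst, so it was a rough guide, but I would add free catalyst.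

The forecast agreed on the choice, gamma: “Gamma is therefore best, though this is rough.” It gave 11.5% at 40 h (range 10.5% to 12.5%), 9.2% after waiting (range 7.5% to 10.8%), which is higher than my low figure, and 13% after the addition (range 10.8% to 15.5%).

The flask gave 10.5% at 40 h, 5.19% after waiting and 15.8% after the addition, so the best option was gamma, with a gain of 5.3 percentage points.

    starting material + free catalyst ⇌ catalyst intermediate A (K = 40.7 /M, k = 2.75 /M/s, Ea = 39.0 kJ/mol, ΔH = −44.0 kJ/mol)
    catalyst intermediate A → free catalyst + target (k = 0.0162 /s, Ea = 100 kJ/mol)
    second substrate + free catalyst ⇌ catalyst intermediate B (K = 12.0 /M, k = 1.34 /M/s, Ea = 39.0 kJ/mol, ΔH = −50.0 kJ/mol)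
    catalyst intermediate B → free catalyst + second product (k = 0.0510 /s, Ea = 94.0 kJ/mol)
    starting material + target → side product (k = 0.00234 /M/s, Ea = 95.0 kJ/mol)
    free catalyst + target → spent catalyst A (k = 0.0120 /M/s, Ea = 58.0 kJ/mol)
    catalyst intermediate A → spent catalyst B (k = 5.36 × 10⁻⁵ /s, Ea = 110 kJ/mol)
    (constants at 100 °C)

The flask was not at rest at 40 h. Over the wait its target fell at 0.0176 /h, lower than the tail rate, and 14.0% of the starting material stood as the wait began. The neighbour with 0.17 mM of free catalyst held 21.2% target and 5.4% starting material at 40 h; if the tail rate is taken to go with the starting material of the flask at 40.0 h and scaled to the neighbour's share, it becomes 0.00877 /h there, as an estimate. Left until 400 h, the flask itself still changed: its target reached 0.391%, its side product 95.5%, and its starting material 3.63%.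

The data come from a simulation from invented constants, and the scatter is random.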